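**Strategy**

Fragransin B1 is a meso 2,5-diaryl-3,4-dimethyltetrahydrofuran (ring atoms O1, C2–C5). The ring is disconnected at C2–C3: C2, which bears an aryl group and O1, is taken back to an aroate carbonyl, and C3, which bears a methyl group, to a methyl ketone carbonyl, the two being held 1,4 by the O1–C5–C4 chain. A low-valent titanium ketone–ester coupling forms C2=C3 and closes the ring as a 4,5-dihydrofuran in one operation. Its precursor is the racemic O-aroylated syn aldol (a 1-aryl-2-methyl-3-oxobutyl aroate), reached by crotylboration, esterification and Wacker oxidation. Face-selective hydrogenation and acid equilibration of C2 and C5 complete the route.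

Key step: step 6

Remark on the chemistry: the target has a mirror plane through O1 and the midpoint of C3–C4 (2S,3S,4R,5R with identical aryl groups), so every chiral intermediate is used as the racemate and its SMILES shows one enantiomer only to fix the relative configuration. The labels O1 and C2–C5 follow the numbering of the target ring throughout. Both aryl units are drawn from one benzylated aldehyde.

**Route**

Step 1
Reactants: 1 syringaldehyde (4-hydroxy-3,5-dimethoxybenzaldehyde)
Product: 2 4-(benzyloxy)-3,5-dimethoxybenzaldehyde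
Conditions: BnBr, K2CO3, DMF, 60 °C
Reagents that add atoms: benzyl bromide, BrCc1ccccc1
Why: Williamson ether synthesis on the acidic para-formyl phenoxide; the benzyl ether should be inert to the boronate, to the Wacker conditions and to low-valent titanium, and leaves later by hydrogenolysis.

Step 2
Reactants: 2 4-(benzyloxy)-3,5-dimethoxybenzaldehyde (part of the batch)
Product: 3 4-(benzyloxy)-3,5-dimethoxybenzoic acid
Conditions: NaClO2, NaH2PO4, 2-methylbut-2-ene, t-BuOH/H2O, rt
Reagents that add atoms: sodium chlorite, [Na+].[O-]Cl=O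
Why: Pinnick oxidation, in which chlorous acid oxidises only the aldehyde while the alkene scavenges hypochlorous acid so that the electron-rich ring should not be chlorinated.

Step 3
Reactants: 2 4-(benzyloxy)-3,5-dimethoxybenzaldehyde; 4 (Z)-crotylboronic acid pinacol ester
Product: 6 syn-(1R*,2S*)-1-[4-(benzyloxy)-3,5-dimethoxyphenyl]-2-methylbut-3-en-1-ol (racemic), via homoallyl pinacol borate 5 (not isolated)
Conditions: 4 (1.3 equiv), toluene (concentrated), rt to 40 °C; then aq. NaHCO3
Reagents that add atoms: none
Why: Crotylboration through a closed six-membered chair transition state in which the aryl group sits equatorial and the Z-methyl axial, which should set C4 and C5 in the syn relationship (racemic), the borate being hydrolysed on work-up.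

Step 4
Reactants: 6 syn homoallylic alcohol; 3 4-(benzyloxy)-3,5-dimethoxybenzoic acid
Product: 7 syn-(1R*,2S*)-1-[4-(benzyloxy)-3,5-dimethoxyphenyl]-2-methylbut-3-en-1-yl 4-(benzyloxy)-3,5-dimethoxybenzoate
Conditions: DCC, DMAP (cat.), CH2Cl2, 0 °C to rt
Reagents that add atoms: none
Why: Steglich esterification through the acylpyridinium ion, which acylates the secondary benzylic alcohol without touching its C–O bond, so both stereocentres are retained and no acid chloride has to be made.

Step 5
Reactants: 7 syn homoallylic aroate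
Product: 8 syn-(1R*,2R*)-1-[4-(benzyloxy)-3,5-dimethoxyphenyl]-2-methyl-3-oxobutyl 4-(benzyloxy)-3,5-dimethoxybenzoate
Conditions: PdCl2 (10 mol%), CuCl, O2 (1 atm), DMF/H2O 7:1, rt
Reagents that add atoms: water, O
Why: Wacker–Tsuji oxidation, in which Markovnikov hydroxypalladation of the terminal alkene and β-hydride elimination should give the methyl ketone under near-neutral conditions that leave the ester, the benzyl ethers and both stereocentres alone.

Step 6
Reactants: 8 syn keto aroate
Product: 9 4,5-cis-(4S*,5R*)-2,5-bis[4-(benzyloxy)-3,5-dimethoxyphenyl]-3,4-dimethyl-4,5-dihydrofuran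
Conditions: TiCl3(DME)1.5 (8 equiv), Zn–Cu (20 equiv), DME, reflux 3 h; then 8 in DME by syringe pump over ca. 20 h, reflux; filtration through Celite/K2CO3
Reagents that add atoms: none
Why: McMurry-type oxo-ester coupling: low-valent titanium reduces the methyl ketone, the more easily reduced of the two carbonyl groups, to a titanium-bound ketyl whose carbon (C3) adds to the aroate carbonyl (C2), and the titanium 1,2-diolate so formed is deoxygenated to the C2=C3 enol ether, driven by the strength of the Ti–O bonds. The closest known reaction type is the titanium-mediated keto-ester cyclisation that gives cyclic enol ethers, furans and benzofurans. The ring (O1, C2, C3, C4, C5) closes in a 5-exo-trig mode, the attacked C=O bond lying outside the ring, with O1–C5–C4 as the pre-existing tether. No stereocentre is formed; C4 and C5 come unchanged from the syn crotylation and become the cis 4-methyl/5-aryl pair. The step needs intramolecular ketone–ester coupling in preference to bimolecular ketone–ketone coupling, which the five-membered closure and the low standing concentration from slow addition should secure, and it needs the β-aroyloxy ketone to escape loss of the aroic acid and enolisation at C4, which is why 8 meets an excess of pre-reduced, non-basic reagent and is consumed as it arrives. Once the ketyl has formed the elimination pathway through the enolate is closed, and aryl benzyl ethers are not expected to react with the reagent.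

Step 7
Reactants: 9 4,5-cis dihydrofuran bis(benzyl ether)
Product: 11 all-cis-(2S,3R,4S,5R)-2,5-bis(4-hydroxy-3,5-dimethoxyphenyl)-3,4-dimethyltetrahydrofuran (meso), via bisphenol dihydrofuran 10 (not isolated)
Conditions: H2 (1–4 atm), 10% Pd/C, EtOAc/THF, rt
Reagents that add atoms: none
Why: Heterogeneous catalytic hydrogenation, in which the aryl benzyl ethers are hydrogenolysed and H2 adds syn to the aryl-conjugated C2=C3 bond from the face opposite the cis C4-methyl and C5-aryl groups, so that C2 and C3 are set with all four substituents on one face and the C3/C4 methyl groups cis as the target requires.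

Step 8
Reactants: 11 all-cis bisphenol tetrahydrofuran
Product: 12 fragransin B1, (2S,3S,4R,5R)-2,5-bis(4-hydroxy-3,5-dimethoxyphenyl)-3,4-dimethyltetrahydrofuran (meso; 2,3-trans, 3,4-cis, 4,5-trans)
Conditions: CF3CO2H (0.2 equiv), CH2Cl2, 0 °C to rt; aq. NaHCO3
Reagents that add atoms: none
Why: Acid-catalysed epimerisation of the benzylic ether centres, in which reversible heterolysis of C2–O1 and C5–O1 to para-hydroxybenzyl cations and reclosure under thermodynamic control should place each aryl group trans to its neighbouring methyl group, while C3 and C4 take no part and stay cis.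

**Compound list**

1 | syringaldehyde (4-hydroxy-3,5-dimethoxybenzaldehyde) | COc1cc(C=O)cc(OC)c1O | starting material
2 | 4-(benzyloxy)-3,5-dimethoxybenzaldehyde | COc1cc(C=O)cc(OC)c1OCc1ccccc1 | intermediate
3 | 4-(benzyloxy)-3,5-dimethoxybenzoic acid | COc1cc(C(=O)O)cc(OC)c1OCc1ccccc1 | intermediate
4 | (Z)-crotylboronic acid pinacol ester | C/C=C\CB1OC(C)(C)C(C)(C)O1 | starting material
5 | pinacol borate of the syn homoallylic alcohol, 2-{[(1R*,2S*)-1-(4-benzyloxy-3,5-dimethoxyphenyl)-2-methylbut-3-en-1-yl]oxy}-4,4,5,5-tetramethyl-1,3,2-dioxaborolane (racemic) | C=C[C@H](C)[C@H](c1cc(OC)c(OCc2ccccc2)c(OC)c1)OB1OC(C)(C)C(C)(C)O1 | intermediate (not isolated)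
6 | syn-(1R*,2S*)-1-[4-(benzyloxy)-3,5-dimethoxyphenyl]-2-methylbut-3-en-1-ol (racemic) | C=C[C@H](C)[C@H](c1cc(OC)c(OCc2ccccc2)c(OC)c1)O | intermediate
7 | syn-(1R*,2S*)-1-[4-(benzyloxy)-3,5-dimethoxyphenyl]-2-methylbut-3-en-1-yl 4-(benzyloxy)-3,5-dimethoxybenzoate (racemic) | C=C[C@H](C)[C@H](c1cc(OC)c(OCc2ccccc2)c(OC)c1)OC(=O)c1cc(OC)c(OCc2ccccc2)c(OC)c1 | intermediate
8 | syn-(1R*,2R*)-1-[4-(benzyloxy)-3,5-dimethoxyphenyl]-2-methyl-3-oxobutyl 4-(benzyloxy)-3,5-dimethoxybenzoate (racemic) | CC(=O)[C@H](C)[C@H](c1cc(OC)c(OCc2ccccc2)c(OC)c1)OC(=O)c1cc(OC)c(OCc2ccccc2)c(OC)c1 | intermediate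
9 | 4,5-cis-(4S*,5R*)-2,5-bis[4-(benzyloxy)-3,5-dimethoxyphenyl]-3,4-dimethyl-4,5-dihydrofuran (racemic) | COc1cc(C2=C(C)[C@H](C)[C@H](c3cc(OC)c(OCc4ccccc4)c(OC)c3)O2)cc(OC)c1OCc1ccccc1 | intermediate
10 | 4,5-cis-(4S*,5R*)-2,5-bis(4-hydroxy-3,5-dimethoxyphenyl)-3,4-dimethyl-4,5-dihydrofuran (racemic) | COc1cc(C2=C(C)[C@H](C)[C@H](c3cc(OC)c(O)c(OC)c3)O2)cc(OC)c1O | intermediate (not isolated)
11 | all-cis-(2S,3R,4S,5R)-2,5-bis(4-hydroxy-3,5-dimethoxyphenyl)-3,4-dimethyltetrahydrofuran (meso) | COc1cc([C@H]2O[C@@H](c3cc(OC)c(O)c(OC)c3)[C@@H](C)[C@H]2C)cc(OC)c1O | intermediate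
12 | fragransin B1, (2S,3S,4R,5R)-2,5-bis(4-hydroxy-3,5-dimethoxyphenyl)-3,4-dimethyltetrahydrofuran (meso) | COc1cc([C@H]2O[C@@H](c3cc(OC)c(O)c(OC)c3)[C@H](C)[C@@H]2C)cc(OC)c1O | target

**Count**

Total step count: 8. Longest linear sequence: 7 steps (steps 1, 3, 4, 5, 6, 7, 8 from syringaldehyde); step 2 is a one-step branch from 2.

**Steps most likely to fail, with fallbacks**

Step 6. The aroate may be lost by β-elimination before the ketyl forms, either through enolisation towards C4 or through Lewis-acid-assisted ionisation of the electron-rich benzylic C5–O bond. Bimolecular ketone coupling may also compete with ring closure. In that case the ring would be built by the furan route, which sets out from 2 and comes back to the route at 11. EtMgBr in THF adds to 2 to give 1-[4-(benzyloxy)-3,5-dimethoxyphenyl]propan-1-ol F1, and MnO2 in CH2Cl2 oxidises this benzylic alcohol to 1-[4-(benzyloxy)-3,5-dimethoxyphenyl]propan-1-one F2. The lithium enolate of F2 (LiN(i-Pr)2, THF, −78 °C) is dimerised oxidatively with CuCl2 to 1,4-bis[4-(benzyloxy)-3,5-dimethoxyphenyl]-2,3-dimethylbutane-1,4-dione F3, whose diastereomer mixture is of no consequence. TsOH in hot toluene closes F3 in a Paal–Knorr cyclodehydration to 2,5-bis[4-(benzyloxy)-3,5-dimethoxyphenyl]-3,4-dimethylfuran F4. Hydrogenation of F4 over 10% Pd/C should add hydrogen to one face of the furan and remove the benzyl groups, giving all-cis 11, which then enters step 8.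

Step 8. On the free bisphenol the benzylic cation may be trapped by the other aryl ring (Friedel–Crafts closure to an aryltetralin), or it may lose the C3 proton and so scramble the C3 configuration, or equilibration may stop at the mono-epimer. The order of events would then be changed, setting out from 9 and coming back at 12. Hydrogenation of 9 over 5% Rh/Al2O3 in EtOAc, which should saturate C2=C3 and leave aryl benzyl ethers intact, gives the all-cis 2,5-bis[4-(benzyloxy)-3,5-dimethoxyphenyl]-3,4-dimethyltetrahydrofuran F5. BF3·OEt2 in CH2Cl2 at −20 to 0 °C then epimerises C2 and C5 at the protected stage, where no quinone methide can form, to the 2,3-trans-3,4-cis-4,5-trans bis(benzyl ether) F6. Hydrogenolysis over 10% Pd/C in EtOAc/THF removes the benzyl groups to give 12. This branch also separates alkene reduction from debenzylation, should ring hydrogenolysis trouble step 7.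

Step 5. Coordination of palladium by the ester may steer attack of water to the terminal carbon (aldehyde), the double bond may migrate, or the product may lose the aroate in the acidic copper chloride medium. The ketone would then be reached in two near-neutral steps, setting out from 7 and coming back at 8. Mukaiyama hydration (Co(acac)2 cat., PhSiH3, O2, i-PrOH, rt) gives the Markovnikov secondary alcohol 1-[4-(benzyloxy)-3,5-dimethoxyphenyl]-3-hydroxy-2-methylbutyl 4-(benzyloxy)-3,5-dimethoxybenzoate F7 as a mixture of carbinol epimers. Dess–Martin periodinane buffered with NaHCO3 in CH2Cl2 oxidises F7 to 8, and is applied promptly to forestall 1,3-acyl migration.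

**Further compounds**

F1 | step 6 | 1-[4-(benzyloxy)-3,5-dimethoxyphenyl]propan-1-ol (racemic) | CCC(O)c1cc(OC)c(OCc2ccccc2)c(OC)c1
F2 | step 6 | 1-[4-(benzyloxy)-3,5-dimethoxyphenyl]propan-1-one | CCC(=O)c1cc(OC)c(OCc2ccccc2)c(OC)c1
F3 | step 6 | 1,4-bis[4-(benzyloxy)-3,5-dimethoxyphenyl]-2,3-dimethylbutane-1,4-dione (meso and racemic diastereomers, used as the mixture) | CC(C(C)C(=O)c1cc(OC)c(OCc2ccccc2)c(OC)c1)C(=O)c1cc(OC)c(OCc2ccccc2)c(OC)c1
F4 | step 6 | 2,5-bis[4-(benzyloxy)-3,5-dimethoxyphenyl]-3,4-dimethylfuran | Cc1c(-c2cc(OC)c(OCc3ccccc3)c(OC)c2)oc(-c2cc(OC)c(OCc3ccccc3)c(OC)c2)c1C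
F5 | step 8 | all-cis-(2S,3R,4S,5R)-2,5-bis[4-(benzyloxy)-3,5-dimethoxyphenyl]-3,4-dimethyltetrahydrofuran (meso) | COc1cc([C@H]2O[C@@H](c3cc(OC)c(OCc4ccccc4)c(OC)c3)[C@@H](C)[C@H]2C)cc(OC)c1OCc1ccccc1
F6 | step 8 | (2S,3S,4R,5R)-2,5-bis[4-(benzyloxy)-3,5-dimethoxyphenyl]-3,4-dimethyltetrahydrofuran (meso; 2,3-trans, 3,4-cis, 4,5-trans) | COc1cc([C@H]2O[C@@H](c3cc(OC)c(OCc4ccccc4)c(OC)c3)[C@H](C)[C@@H]2C)cc(OC)c1OCc1ccccc1
F7 | step 5 | (1R*,2S*)-1-[4-(benzyloxy)-3,5-dimethoxyphenyl]-3-hydroxy-2-methylbutyl 4-(benzyloxy)-3,5-dimethoxybenzoate (epimer mixture at C3 of the butyl chain) | CC(O)[C@H](C)[C@H](c1cc(OC)c(OCc2ccccc2)c(OC)c1)OC(=O)c1cc(OC)c(OCc2ccccc2)c(OC)c1
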